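The route rests on cutting the C8–O4' ether bond. C8, the only stereocentre, is a methyl-bearing CH between the C7 ketone on the 3,4,5-trimethoxyphenyl ring (ring A) and the ether oxygen at C4' of the 3',5'-dimethoxycinnamyl ring (ring B). This acyl/H/aryloxy pattern is what an acyl carbene leaves after entering a phenol O–H bond. A single catalytic operation therefore joins both halves, forms C8–O4' and C8–H, and fixes (R)-C8 through proton delivery by a chiral phosphoric acid. Its precursors are the α-methyl α-diazo ketone of ring A and sinapyl alcohol carrying a silyl ether at O9' and a free phenol.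

Key step: step 8

Assumption: neolignan numbering is used (C7 ketone carbon, C8 stereocentre, C9 its methyl; primed atoms belong to ring B and its C7'=C8'–C9' chain); because the sense of induction cannot be predicted for this new substrate pair, both antipodes of the acid are screened and the one giving (R)-C8 is used, the assignment being checked by chiral HPLC against the lactate-derived sample of 13 described in the fallback to step 8.

Step 1
Reactants: 1 3,4,5-trimethoxybenzaldehyde; 2 ethylmagnesium bromide
Product: 3 (±)-1-(3,4,5-trimethoxyphenyl)propan-1-ol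
Conditions: 2 (1.2 equiv), THF, 0 °C → rt; sat. aq NH4Cl
Reagents that add atoms: none
Why: Grignard 1,2-addition to a non-enolisable aromatic aldehyde is dependable, and the carbinol centre, formed racemic, is erased in step 2.

Step 2
Reactants: 3 (±)-1-(3,4,5-trimethoxyphenyl)propan-1-ol
Product: 4 1-(3,4,5-trimethoxyphenyl)propan-1-one
Conditions: activated MnO2 (10 equiv), CH2Cl2, rt
Reagents that add atoms: none
Why: Heterogeneous MnO2 oxidation of an electron-rich benzylic alcohol runs under neutral conditions, stops at the ketone and leaves the aryl methyl ethers untouched.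

Step 3
Reactants: 4 1-(3,4,5-trimethoxyphenyl)propan-1-one
Product: 6 (±)-4,4,4-trifluoro-2-methyl-1-(3,4,5-trimethoxyphenyl)butane-1,3-dione, via lithium enolate 5 (not isolated)
Conditions: LiHMDS (1.1 equiv), THF, −78 °C; CF3CO2CH2CF3 (1.2 equiv), −78 °C; 5% aq HCl; crude taken on at once
Reagents that add atoms: 2,2,2-trifluoroethyl trifluoroacetate, FC(F)(F)COC(=O)C(F)(F)F
Why: Crossed Claisen-type C-acylation of the preformed lithium enolate by the very electrophilic trifluoroacetate ester makes C8 acidic enough for diazo transfer, which the simple propiophenone is not.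

Step 4
Reactants: 6 (±)-4,4,4-trifluoro-2-methyl-1-(3,4,5-trimethoxyphenyl)butane-1,3-dione
Product: 7 2-diazo-1-(3,4,5-trimethoxyphenyl)propan-1-one
Conditions: p-ABSA (1.5 equiv), Et3N (1.5 equiv), H2O (1 equiv), MeCN, rt; stored cold in the dark
Reagents that add atoms: 4-acetamidobenzenesulfonyl azide (p-ABSA), CC(=O)Nc1ccc(cc1)S(=O)(=O)N=[N+]=[N-]
Why: In this deacylative Regitz diazo transfer the ammonium enolate of 6 attacks the terminal azide nitrogen and the adduct fragments, passing the trifluoroacetyl group to the sulfonamide nitrogen and leaving the α-methyl diazo ketone.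

Step 5
Reactants: 8 (E)-sinapic acid
Product: 9 methyl (E)-sinapate
Conditions: MeOH, cat. H2SO4, reflux
Reagents that add atoms: methanol, CO
Why: Fischer esterification touches neither the phenol nor the E-alkene and gives a soluble substrate for hydride reduction.

Step 6
Reactants: 9 methyl (E)-sinapate
Product: 10 (E)-sinapyl alcohol
Conditions: DIBAL-H (3.5 equiv), toluene, 0 °C; aq Rochelle salt; product kept under argon and used promptly
Reagents that add atoms: none
Why: DIBAL-H reduces conjugated esters by clean 1,2-hydride delivery to the allylic alcohol; one equivalent is consumed by the phenol as its aluminium phenoxide, and the E geometry is retained.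

Step 7
Reactants: 10 (E)-sinapyl alcohol
Product: 11 4-[(E)-3-(tert-butyldimethylsilyloxy)prop-1-en-1-yl]-2,6-dimethoxyphenol
Conditions: TBSCl (1.05 equiv), imidazole (2 equiv), DMF, 0 °C
Reagents that add atoms: tert-butyldimethylsilyl chloride, CC(C)(C)[Si](C)(C)Cl
Why: In this chemoselective imidazole-mediated silylation the open primary allylic hydroxyl should take up one equivalent of the bulky chlorosilane much faster than the phenol, which is flanked by two ortho methoxy groups and hydrogen-bonded to them.

Step 8
Reactants: 7 2-diazo-1-(3,4,5-trimethoxyphenyl)propan-1-one; 11 4-[(E)-3-(tert-butyldimethylsilyloxy)prop-1-en-1-yl]-2,6-dimethoxyphenol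
Product: 13 (R)-2-{4-[(E)-3-(tert-butyldimethylsilyloxy)prop-1-en-1-yl]-2,6-dimethoxyphenoxy}-1-(3,4,5-trimethoxyphenyl)propan-1-one, via aryloxy enol 12 (not isolated)
Conditions: Rh2(TPA)4 (2 mol %), 6,6'-bis(2,4,6-triisopropylphenyl)-SPINOL phosphoric acid (5 mol %, antipode chosen by screening), 4 Å MS, CH2Cl2, −40 °C; 7 (1.5 equiv) by syringe pump over 6 h; filtration through neutral silica
Reagents that add atoms: none
Why: Proposed new method: Rh2(TPA)4 expels N2 from 7 to give an electrophilic acyl(methyl)carbene on rhodium, the phenol oxygen of 11 adds to it, and the oxonium ylide sheds the metal to leave the free enol 12, which the chiral phosphoric acid protonates at C8. The closest known reaction types are copper/chiral spiro-bisoxazoline insertion of α-diazopropionates into phenol O–H bonds and dirhodium/chiral phosphoric acid insertion of α-diazo ketones into N–H and alcohol O–H bonds, whereas an α-methyl α-diazo aryl ketone has not been paired with a doubly ortho-substituted phenol. No ring closes; the bonds formed are C8–O4' and C8–H. C8 is controlled solely by the acid, which binds the enol O–H with its P=O and hands its own proton to one enol face inside the 6,6'-diaryl pocket, so the antipode giving (R) is picked by experiment. Chemoselectivity must favour phenol capture over the 1,2-hydride shift to the aryl vinyl ketone, cyclopropanation of the C7'=C8' alkene and insertion into other O–H bonds: the crowded triphenylacetate ligands, the low temperature and the slow feed of 7 hold back hydride shift and carbene dimerisation, silylation of O9' and the sieves leave the phenol as the only O–H donor, and the 1,2-disubstituted alkene is a poorer trap for an acceptor carbene than a polar O–H bond. Prompt removal of the acid on neutral silica keeps the product from re-enolising.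

Step 9
Reactants: 13 (R)-2-{4-[(E)-3-(tert-butyldimethylsilyloxy)prop-1-en-1-yl]-2,6-dimethoxyphenoxy}-1-(3,4,5-trimethoxyphenyl)propan-1-one
Product: 14 (R)-2-{4-[(E)-3-hydroxyprop-1-en-1-yl]-2,6-dimethoxyphenoxy}-1-(3,4,5-trimethoxyphenyl)propan-1-one (CNP0171423.1)
Conditions: Et3N·3HF (5 equiv), THF, 0 °C → rt; pH 7 phosphate buffer
Reagents that add atoms: none
Why: Fluoride-driven Si–O cleavage in a weakly acidic medium free of unprotonated amine removes the primary silyl ether without forming an enolate at C8 or a cinnamyl cation at C9', so the (R) centre and the E-alkene should persist.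

Compound list
1 | 3,4,5-trimethoxybenzaldehyde | COc1cc(C=O)cc(OC)c1OC | starting material
2 | ethylmagnesium bromide | CC[Mg]Br | starting material
3 | (±)-1-(3,4,5-trimethoxyphenyl)propan-1-ol | CCC(O)c1cc(OC)c(OC)c(OC)c1 | intermediate
4 | 1-(3,4,5-trimethoxyphenyl)propan-1-one | CCC(=O)c1cc(OC)c(OC)c(OC)c1 | intermediate
5 | lithium 1-(3,4,5-trimethoxyphenyl)prop-1-en-1-olate (lithium enolate of 4, not isolated) | [Li]OC(=CC)c1cc(OC)c(OC)c(OC)c1 | intermediate
6 | (±)-4,4,4-trifluoro-2-methyl-1-(3,4,5-trimethoxyphenyl)butane-1,3-dione | CC(C(=O)C(F)(F)F)C(=O)c1cc(OC)c(OC)c(OC)c1 | intermediate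
7 | 2-diazo-1-(3,4,5-trimethoxyphenyl)propan-1-one | CC(=[N+]=[N-])C(=O)c1cc(OC)c(OC)c(OC)c1 | intermediate
8 | (E)-sinapic acid | COc1cc(/C=C/C(=O)O)cc(OC)c1O | starting material
9 | methyl (E)-sinapate | COC(=O)/C=C/c1cc(OC)c(O)c(OC)c1 | intermediate
10 | (E)-sinapyl alcohol | COc1cc(/C=C/CO)cc(OC)c1O | intermediate
11 | 4-[(E)-3-(tert-butyldimethylsilyloxy)prop-1-en-1-yl]-2,6-dimethoxyphenol | COc1cc(/C=C/CO[Si](C)(C)C(C)(C)C)cc(OC)c1O | intermediate
12 | 2-{4-[(E)-3-(tert-butyldimethylsilyloxy)prop-1-en-1-yl]-2,6-dimethoxyphenoxy}-1-(3,4,5-trimethoxyphenyl)prop-1-en-1-ol (enol, enol geometry undefined, not isolated) | CC(Oc1c(OC)cc(/C=C/CO[Si](C)(C)C(C)(C)C)cc1OC)=C(O)c1cc(OC)c(OC)c(OC)c1 | intermediate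
13 | (R)-2-{4-[(E)-3-(tert-butyldimethylsilyloxy)prop-1-en-1-yl]-2,6-dimethoxyphenoxy}-1-(3,4,5-trimethoxyphenyl)propan-1-one | COc1cc(C(=O)[C@@H](C)Oc2c(OC)cc(/C=C/CO[Si](C)(C)C(C)(C)C)cc2OC)cc(OC)c1OC | intermediate
14 | (R)-2-{4-[(E)-3-hydroxyprop-1-en-1-yl]-2,6-dimethoxyphenoxy}-1-(3,4,5-trimethoxyphenyl)propan-1-one (CNP0171423.1) | COc1cc(C(=O)[C@@H](C)Oc2c(OC)cc(/C=C/CO)cc2OC)cc(OC)c1OC | target

Total step count: 9
Longest linear sequence: 6 (steps 1, 2, 3, 4, 8, 9)

Steps most likely to fail

Step 8. Three processes threaten this step.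
- Hydride migration from the methyl group within the carbene may outrun capture by the crowded phenol.
- An achiral proton relay by a second phenol molecule or trace water may erode the facial selectivity at C8.
- The sense of induction is unknown.

The fallback uses known chemistry only and runs from 11 back to 13. The C8–O4' bond is made by SN2 displacement and the configuration is taken from the chiral pool.
- Phenol 11 and commercial methyl (S)-lactate undergo a Mitsunobu reaction (PPh3, DIAD, THF, 0 °C → rt). Inversion gives methyl (R)-2-{4-[(E)-3-(tert-butyldimethylsilyloxy)prop-1-en-1-yl]-2,6-dimethoxyphenoxy}propanoate F1.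
- MeNH(OMe)·HCl and i-PrMgCl (THF, −20 °C) turn it into (R)-2-{4-[(E)-3-(tert-butyldimethylsilyloxy)prop-1-en-1-yl]-2,6-dimethoxyphenoxy}-N-methoxy-N-methylpropanamide F2.
- 3,4,5-Trimethoxyphenylmagnesium bromide F3 is made from commercial 5-bromo-1,2,3-trimethoxybenzene and Mg in THF.
- F3 adds to F2 at −20 → 0 °C (Weinreb ketone synthesis), and a cold NH4Cl quench of the chelated adduct releases 13.

This material also serves as the authentic (R) reference for the insertion product.

Step 9. Slow enolisation at C8 during prolonged contact with the fluoride source, or solvolytic loss of the oxygen at the electron-rich cinnamyl position C9', would damage the product at the last stage. The fallback runs from 10 back to 14 and replaces the silyl ether by an enzyme-labile ester, so that unmasking takes place at neutral pH.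
- Immobilised Candida antarctica lipase B and vinyl acetate (MTBE, rt) acylate only the primary hydroxyl of 10, giving (E)-sinapyl acetate F4.
- F4 is coupled with 7 under the catalysts of step 8 to give (R)-(E)-3-{3,5-dimethoxy-4-[1-oxo-1-(3,4,5-trimethoxyphenyl)propan-2-yloxy]phenyl}prop-2-en-1-yl acetate F5.
- The same lipase with n-butanol in MTBE (30 °C) transfers the acetyl group to butanol and releases 14.

Step 7. Discrimination between the two hydroxyl groups may be incomplete, so that silylation also occurs at the phenol. The fallback runs from 10 back to 11 and moves the selection from the silylation to the desilylation.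
- Excess TBSCl and imidazole (DMF, rt) give the bis-silyl ether tert-butyl{4-[(E)-3-(tert-butyldimethylsilyloxy)prop-1-en-1-yl]-2,6-dimethoxyphenoxy}dimethylsilane F6.
- K2CO3 in MeOH (rt) then cleaves only the aryl silyl ether, because phenoxide is by far the better leaving group at silicon. This returns 11.

Further compounds
F1 | step 8 | methyl (R)-2-{4-[(E)-3-(tert-butyldimethylsilyloxy)prop-1-en-1-yl]-2,6-dimethoxyphenoxy}propanoate | COC(=O)[C@@H](C)Oc1c(OC)cc(/C=C/CO[Si](C)(C)C(C)(C)C)cc1OC
F2 | step 8 | (R)-2-{4-[(E)-3-(tert-butyldimethylsilyloxy)prop-1-en-1-yl]-2,6-dimethoxyphenoxy}-N-methoxy-N-methylpropanamide | CON(C)C(=O)[C@@H](C)Oc1c(OC)cc(/C=C/CO[Si](C)(C)C(C)(C)C)cc1OC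
F3 | step 8 | 3,4,5-trimethoxyphenylmagnesium bromide | COc1cc([Mg]Br)cc(OC)c1OC
F4 | step 9 | (E)-sinapyl acetate | COc1cc(/C=C/COC(C)=O)cc(OC)c1O
F5 | step 9 | (R)-(E)-3-{3,5-dimethoxy-4-[1-oxo-1-(3,4,5-trimethoxyphenyl)propan-2-yloxy]phenyl}prop-2-en-1-yl acetate | COc1cc(C(=O)[C@@H](C)Oc2c(OC)cc(/C=C/COC(C)=O)cc2OC)cc(OC)c1OC
F6 | step 7 | tert-butyl{4-[(E)-3-(tert-butyldimethylsilyloxy)prop-1-en-1-yl]-2,6-dimethoxyphenoxy}dimethylsilane | COc1cc(/C=C/CO[Si](C)(C)C(C)(C)C)cc(OC)c1O[Si](C)(C)C(C)(C)C
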